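| setting | green | ochre | cedar | larch |
|---|---|---|---|---|
| free monomer | 0.25 M | 0.25 M | 0.25 M | 0.25 M |
| transfer agent | 1.7 mM | 6.4 mM | 7.50 mM | 2.00 mM |
| initiator | 12 mM | 12 mM | 12 mM | 12 mM |
| remark | run made earlier | run made earlier |  |  |
| time |  |  | 12 h | 12 h |

| run | time / h | monomer in chains / % |
|---|---|---|
| green | 1.33 | 31.3 |
| green | 2.50 | 49.3 |
| green | 4.00 | 65.4 |
| green | 5.00 | 74.6 |
| green | 6.00 | 80.4 |
| green | 8.00 | 87.6 |
| ochre | 0.667 | 11.3 |
| ochre | 1.00 | 17.1 |
| ochre | 1.50 | 23.3 |
| ochre | 2.50 | 32.2 |
| ochre | 4.00 | 46.6 |
| ochre | 6.00 | 60.0 |
| ochre | 8.00 | 68.6 |

(each reading ± 1 percentage point)

- the average divides the monomer in chains by the number of chains begun, living and dead together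
- the numbers in the tables scatter by 1 percentage point (one standard deviation)
- the earlier runs do not show the number of chains; that part of a forecast is a guess

- which of the two ends with the longer chains by the average number of monomer units in a chain (chains begun, living or dead) ("neither" if they lie within 10%) (cedar / larch / neither)
- average number of monomer units in a chain (chains begun, living or dead) at the end, cedar
- average number of monomer units in a chain (chains begun, living or dead) at the end, larch

- In the closed vessel of the green run, the logarithm of one over the fraction of free monomer left climbs from 1.06 at 4.00 h to 2.09 at 8.00 h, keeping step with time as a pseudo-first-order decay does.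
- At 8.00 h the green and ochre runs stand in the ratio 1.80 on that logarithm, while their charges of initiator minus transfer agent stand in the ratio 1.84, so the readings look as if each transfer agent cancels one initiator and the pace follows the remainder.
- Scaling the green run by that remainder and by time, this reckoning gives larch 3.04 as its fold number, the logarithm of one over the fraction of free monomer left at the end, and cedar 1.37, so the fractions left are 4.78% in larch and 25.5% in cedar.
- One number falls short here, since it gives monomer in chains but the readings show no chain count; guessing one chain per initiator charged, this reckoning puts cedar at 15.5 and larch at 19.8, so larch ends longer.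
- The forecast, holding that “more transfer agent retards the rate”, says larch, with 15 for cedar and 31 for larch; this reckoning shares its choice but puts larch lower.
- The simulation gives larch, with 16.2 for cedar and 20.8 for larch.

    free monomer + initiator → living end + monomer in chains (k = 0.530 /M/min)
    free monomer + living end → monomer in chains + living end, rate k2*[living end]*[free monomer] (k = 0.450 /M/min)
    initiator → spent initiator (k = 0.00570 /min)
    living end + transfer agent → dead chain (kL = 12.0 /M/min)

- Larch ends with the longer chains because of the difference in transfer agent : larch given cedar's charge of transfer agent ends at 16.2 in place of 20.8. At the end, living ends plus dead chains come to 11.5 mM in cedar and 11.5 mM in larch, but the living ends stand at 0.00399 M in cedar against 0.00948 M in larch, and cedar keeps 26% of its free monomer and larch 4.5%, where the fold numbers gave 25.5% and 4.78%. The forecast counted 7.5 mM of chains in larch, and there its 31 parts from 20.8.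
- A neighbour of larch charged with 0.0030 M of initiator has the fold number 0.304, hence 73.8% of its free monomer left and, at one chain per initiator charged, a length of 21.8; the simulation leaves 71% and gives 24.9.

(The readings are simulated on assumed constants; noise was put on by code.)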